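**Plan**
- Cuts: the C11–O aryl ether last; then C3–C4 and C5–C10 together, which opens rings A and B to one chain; in the chain C8–C9 (sigmatropic), C4=C5 (metathesis) and C1–C10 (carbonyl addition).
- Enabling feature: ring A is a cyclohexene (C1=C2) whose two allylic ring bonds C3–C4 and C5–C10 form a Diels–Alder retron: diene C10=C1–C2=C3 (C3 as silyl enol ether), dienophile C4=C5, and the C6–C9 chain between them becomes ring B.
- Helpers: a formyl group in place of one C4 methyl (activation and endo control, later reduced to CH3); CH2SPh on C8 (equatorial anchor for face control, later eliminated to the C8=C12 methylene); O3 as silyl ether (later oxidised to the enone).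
- Forward: linear chain assembly (steps 1–11), both rings at once (step 12), adjustment of C4, C8 and C3, then Mitsunobu coupling with isofraxidin.
- Stereochemistry: C1 carbinol by catalytic asymmetric vinylation; transferred to C9 and C8 by Ireland–Claisen rearrangement; C5 and C10 from C8/C9 in the cycloaddition; the centres at C1, C3, C4 and C8 are erased later.

Key step: step 12

Remark: drimane numbering is used for all intermediates, also the open-chain ones (C1–C10 ring carbons, C11 = CH2O on C9, C12 = carbon on C8).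

**Step 1**
Reactants: 1 but-2-yn-1-ol
Product: 2 (2Z)-3-iodobut-2-en-1-ol
Conditions: NaAlH2(OCH2CH2OMe)2, THF, 0 °C to rt; then I2, −78 to 0 °C
Reagents that add atoms: iodine, II
Why: Alkoxide-directed trans-hydroalumination of the propargylic alcohol puts aluminium on C3 and iodinolysis with retention gives the (Z)-vinyl iodide (hydroalumination–iodination), whose geometry later keeps C1 and C11 cis on the trisubstituted alkene.

**Step 2**
Reactants: 2 (2Z)-3-iodobut-2-en-1-ol
Product: 3 tert-butyl{[(2Z)-3-iodobut-2-en-1-yl]oxy}diphenylsilane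
Conditions: TBDPSCl, imidazole, CH2Cl2, rt
Reagents that add atoms: tert-butyl(chloro)diphenylsilane, CC(C)(C)[Si](Cl)(c1ccccc1)c1ccccc1
Why: O-Silylation masks O11 with a group that should survive organolithium, amide base, hydride, Lewis acid and HF·pyridine and is removed by fluoride at the end.

**Step 3**
Reactants: 3 tert-butyl{[(2Z)-3-iodobut-2-en-1-yl]oxy}diphenylsilane; 4 3-(tert-butyldimethylsilyloxy)propanal
Product: 7 (3R,4Z)-1-(tert-butyldimethylsilyloxy)-6-(tert-butyldiphenylsilyloxy)-4-methylhex-4-en-3-ol, via vinyllithium 5 (not isolated), via vinylzinc bromide 6 (not isolated)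
Conditions: t-BuLi (2 equiv), Et2O, −78 °C; ZnBr2, −78 to 0 °C; TEEDA, (−)-MIB (10 mol%), then 4, toluene, 0 °C
Reagents that add atoms: none
Why: Iodine–lithium exchange with retention, transmetalation to zinc and amino-alcohol-catalysed asymmetric 1,2-addition of the vinylzinc to the aldehyde should deliver the (R)-carbinol by Si-face attack, the diamine sequestering the lithium halides that would otherwise promote a racemic background addition.

**Step 4**
Reactants: 7 (3R,4Z)-allylic alcohol; 8 hex-5-enoic acid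
Product: 9 (3R,4Z)-1-(tert-butyldimethylsilyloxy)-6-(tert-butyldiphenylsilyloxy)-4-methylhex-4-en-3-yl hex-5-enoate
Conditions: DCC, DMAP (cat.), CH2Cl2, 0 °C to rt
Reagents that add atoms: none
Why: Carbodiimide (Steglich) esterification of the secondary allylic alcohol attaches C12 and C5–C8 as the ester needed for the sigmatropic step.

**Step 5**
Reactants: 9 allylic hex-5-enoate
Product: 12 (2S,3S,4E)-2-(but-3-en-1-yl)-3-[(tert-butyldiphenylsilyloxy)methyl]-7-(tert-butyldimethylsilyloxy)-4-methylhept-4-enoic acid, via silyl ketene acetal 10 (not isolated), via trimethylsilyl ester 11 (not isolated)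
Conditions: LiN(i-Pr)2, Me3SiCl, THF, −78 °C, then 50 °C; dilute aqueous citric acid
Reagents that add atoms: none
Why: Ireland–Claisen rearrangement, in which kinetic enolisation in THF gives the ketene acetal with the alkyl chain cis to the allyloxy oxygen and the chair transition state with the C1 substituent equatorial (enforced by A(1,3) strain of the Z-alkene) transfers the C1 configuration to C9, sets C8 syn to it and forms the (E)-C10=C1 alkene.

**Step 6**
Reactants: 12 heptenoic acid
Product: 13 (2S,3S,4E)-2-(but-3-en-1-yl)-3-[(tert-butyldiphenylsilyloxy)methyl]-7-(tert-butyldimethylsilyloxy)-4-methylhept-4-en-1-ol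
Conditions: LiAlH4, Et2O, 0 °C
Reagents that add atoms: none
Why: Hydride reduction of the carboxylic acid to the primary C12 alcohol, under which both silyl ethers and the isolated alkenes are inert.

**Step 7**
Reactants: 13 primary alcohol
Product: 14 (5S,6S,7E)-5-[(phenylsulfanyl)methyl]-6-[(tert-butyldiphenylsilyloxy)methyl]-10-(tert-butyldimethylsilyloxy)-7-methyldeca-1,7-diene
Conditions: PhSSPh, Bu3P, THF, rt
Reagents that add atoms: diphenyl disulfide, c1ccccc1SSc1ccccc1
Why: Phosphine–disulfide redox condensation converts the primary alcohol by SN2 into the phenyl sulfide, a thermally robust group that serves as the equatorial anchor on C8 in the cycloaddition and later as the precursor of the exocyclic methylene.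

**Step 8**
Reactants: 14 phenyl sulfide; 15 methacrolein
Product: 16 (2E,6S,7S,8E)-6-[(phenylsulfanyl)methyl]-7-[(tert-butyldiphenylsilyloxy)methyl]-11-(tert-butyldimethylsilyloxy)-2,8-dimethylundeca-2,8-dienal
Conditions: second-generation Grubbs catalyst (H2IMes)(PCy3)Cl2Ru=CHPh (5 mol%), excess 15, CH2Cl2, 40 °C
Reagents that add atoms: none
Why: Olefin cross-metathesis of the monosubstituted alkene with methacrolein should give the (E)-2-methylenal selectively, the trisubstituted alkene being inert and the product too electron-poor to react further.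

**Step 9**
Reactants: 16 silyl-protected enal
Product: 17 (2E,6S,7S,8E)-11-hydroxy-6-[(phenylsulfanyl)methyl]-7-[(tert-butyldiphenylsilyloxy)methyl]-2,8-dimethylundeca-2,8-dienal
Conditions: HF·pyridine, pyridine, THF, 0 °C
Reagents that add atoms: none
Why: Selective desilylation, since buffered HF·pyridine cleaves the primary tert-butyldimethylsilyl ether much faster than the tert-butyldiphenylsilyl ether.

**Step 10**
Reactants: 17 hydroxy enal
Product: 18 (2E,6S,7S,8E)-6-[(phenylsulfanyl)methyl]-7-[(tert-butyldiphenylsilyloxy)methyl]-2,8-dimethylundeca-2,8-dienedial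
Conditions: Dess–Martin periodinane, NaHCO3, CH2Cl2, 0 °C
Reagents that add atoms: none
Why: Dess–Martin oxidation under buffered conditions gives the β,γ-unsaturated C3 aldehyde without migration of the C10=C1 double bond into conjugation.

**Step 11**
Reactants: 18 dialdehyde
Product: 19 (2E,6S,7S,8E,10E)-11-(tert-butyldimethylsilyloxy)-6-[(phenylsulfanyl)methyl]-7-[(tert-butyldiphenylsilyloxy)methyl]-2,8-dimethylundeca-2,8,10-trienal
Conditions: TBSOTf (1.05 equiv), Et3N, CH2Cl2, −78 °C
Reagents that add atoms: tert-butyldimethylsilyl trifluoromethanesulfonate, CC(C)(C)[Si](C)(C)OS(=O)(=O)C(F)(F)F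
Why: Soft enolisation (O-silylation, then α-deprotonation by the amine) converts the doubly activated CH2–CHO unit into the (1E,3E)-silyl dienol ether with retention of the C10=C1 geometry, while at −78 °C the conjugated enal, which could only react by slower γ-deprotonation, should stay untouched.

**Step 12**
Reactants: 19 silyloxy-triene enal
Product: 20 (3S,4R,5S,8S,9S,10R)-3-(tert-butyldimethylsilyloxy)-11-(tert-butyldiphenylsilyloxy)-12-(phenylsulfanyl)-4-formyl-4-nor-drim-1-ene (trans-fused; 3-OTBS cis to 4-CHO; 8-CH2SPh cis to 9-CH2OTBDPS; 9-CH2OTBDPS trans to 10-CH3)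
Conditions: Me2AlCl (1.2 equiv), CH2Cl2, −78 to −30 °C
Reagents that add atoms: none
Why: Coordination of Me2AlCl to the formyl oxygen lowers the LUMO of the (E)-2-methylenal C4=C5, which adds suprafacially across C10 and C3 of the s-cis (1E,3E)-1-silyloxy diene in an asynchronous [4π+2π] cycloaddition in which the C5–C10 bond leads (the charge developing at C3 is stabilised by the silyloxy group) and the C3–C4 bond follows. The closest known reaction type is the Lewis-acid-promoted intramolecular Diels–Alder reaction of 2,8,10-undecatrienals and of 1-oxygenated dienes, which gives trans-fused octalins through the endo transition state. Ring A (C10–C1=C2–C3–C4–C5) is the cyclohexene made by the cycloaddition itself, and ring B (C5–C6–C7–C8–C9–C10) closes through the four-carbon tether in a chair-like six-membered array (type 1 cyclisation, tether on the diene terminus). C5 and C10 become trans because the formyl group and H5 are endo while C6 and the C4 methyl group are exo (E dienophile, endo rule reinforced by the Lewis acid); C3 and C4 follow from the (1E) enol ether and the endo formyl group and are erased later. The diene face is fixed by the tether stereocentres: CH2SPh on C8 must be equatorial, since an axial position would place it 1,3-syn to the inside methyl group on C10, and this forces the cis-related CH2OTBDPS group on C9 into the axial position anti to that methyl group, which is the C9/C10 relation of the target. The step thus needs endo selectivity and one diene face out of two, secured by the (E)-formyl activator and by the equatorial C8 anchor, while regiochemistry is enforced by the tether.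

**Step 13**
Reactants: 20 formyl cycloadduct
Product: 22 (3S,5S,8S,9S,10R)-3-(tert-butyldimethylsilyloxy)-11-(tert-butyldiphenylsilyloxy)-12-(phenylsulfanyl)drim-1-ene, via tosylhydrazone 21 (not isolated)
Conditions: TsNHNH2, EtOH, 50 °C; then catecholborane, CHCl3, 0 °C; NaOAc·3H2O, reflux
Reagents that add atoms: none
Why: Caglioti-type reductive deoxygenation, in which the tosylhydrazone is reduced by catecholborane and the resulting diazene loses N2, turns the formyl helper into the second methyl group on C4 without touching alkene, sulfide or silyl ethers.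

**Step 14**
Reactants: 22 sulfide with gem-dimethyl group
Product: 24 (3S,5S,9S,10R)-3-(tert-butyldimethylsilyloxy)-11-(tert-butyldiphenylsilyloxy)drima-1,8(12)-diene, via sulfoxide 23 (not isolated)
Conditions: mCPBA (1.0 equiv), CH2Cl2, −78 °C; then CaCO3, xylene, 140 °C
Reagents that add atoms: none
Why: Oxidation of the sulfide to the sulfoxide and thermal syn-elimination (sulfoxide pyrolysis) can only use H8, the single β-hydrogen, so that the exocyclic C8=C12 double bond forms regiospecifically and the C8 stereocentre, no longer needed, disappears.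

**Step 15**
Reactants: 24 bis-silyl ether
Product: 25 (3S,5S,9S,10R)-drima-1,8(12)-diene-3,11-diol
Conditions: Bu4NF, THF, 50 °C
Reagents that add atoms: none
Why: Fluoride-mediated desilylation removes both silyl ethers to give the diol.

**Step 16**
Reactants: 25 diol
Product: 26 (5S,9S,10R)-11-hydroxydrima-1,8(12)-dien-3-one
Conditions: MnO2, CH2Cl2, rt
Reagents that add atoms: none
Why: Chemoselective allylic oxidation, since MnO2 oxidises only the allylic secondary alcohol, gives the C1=C2–C3=O enone and leaves the primary C11 alcohol free.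

**Step 17**
Reactants: 26 enone alcohol; 27 isofraxidin (7-hydroxy-6,8-dimethoxy-2H-chromen-2-one)
Product: 28 7-{[(1S,4aS,8aR)-5,5,8a-trimethyl-2-methylidene-6-oxo-1,2,3,4,4a,5,6,8a-octahydronaphthalen-1-yl]methoxy}-6,8-dimethoxy-2H-chromen-2-one
Conditions: PPh3, DIAD, THF, 0 °C to rt
Reagents that add atoms: none
Why: Mitsunobu etherification of the primary alcohol with the acidic phenol forms the C11–O aryl ether under neutral conditions that spare enone, exocyclic alkene and coumarin lactone, and no stereocentre is involved.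

**Compound list**
1 | but-2-yn-1-ol | CC#CCO | starting material
2 | (2Z)-3-iodobut-2-en-1-ol | C/C(I)=C/CO | intermediate
3 | tert-butyl{[(2Z)-3-iodobut-2-en-1-yl]oxy}diphenylsilane | C/C(I)=C/CO[Si](c1ccccc1)(c1ccccc1)C(C)(C)C | intermediate
4 | 3-(tert-butyldimethylsilyloxy)propanal | O=CCCO[Si](C)(C)C(C)(C)C | starting material
5 | (2E)-4-(tert-butyldiphenylsilyloxy)but-2-en-2-yllithium | [Li]/C(C)=C\CO[Si](c1ccccc1)(c1ccccc1)C(C)(C)C | intermediate
6 | [(2Z)-4-(tert-butyldiphenylsilyloxy)but-2-en-2-yl]zinc bromide | Br[Zn]/C(C)=C\CO[Si](c1ccccc1)(c1ccccc1)C(C)(C)C | intermediate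
7 | (3R,4Z)-1-(tert-butyldimethylsilyloxy)-6-(tert-butyldiphenylsilyloxy)-4-methylhex-4-en-3-ol | O[C@H](CCO[Si](C)(C)C(C)(C)C)/C(C)=C\CO[Si](c1ccccc1)(c1ccccc1)C(C)(C)C | intermediate
8 | hex-5-enoic acid | C=CCCCC(=O)O | starting material
9 | (3R,4Z)-1-(tert-butyldimethylsilyloxy)-6-(tert-butyldiphenylsilyloxy)-4-methylhex-4-en-3-yl hex-5-enoate | C=CCCCC(=O)O[C@H](CCO[Si](C)(C)C(C)(C)C)/C(C)=C\CO[Si](c1ccccc1)(c1ccccc1)C(C)(C)C | intermediate
10 | O-trimethylsilyl ketene acetal of 9 (chain cis to the allyloxy oxygen) | C=CCC/C=C(O[Si](C)(C)C)\O[C@H](CCO[Si](C)(C)C(C)(C)C)/C(C)=C\CO[Si](c1ccccc1)(c1ccccc1)C(C)(C)C | intermediate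
11 | trimethylsilyl ester of acid 12 | C[Si](C)(C)OC(=O)[C@@H](CCC=C)[C@H](CO[Si](c1ccccc1)(c1ccccc1)C(C)(C)C)/C(C)=C/CCO[Si](C)(C)C(C)(C)C | intermediate
12 | (2S,3S,4E)-2-(but-3-en-1-yl)-3-[(tert-butyldiphenylsilyloxy)methyl]-7-(tert-butyldimethylsilyloxy)-4-methylhept-4-enoic acid | OC(=O)[C@@H](CCC=C)[C@H](CO[Si](c1ccccc1)(c1ccccc1)C(C)(C)C)/C(C)=C/CCO[Si](C)(C)C(C)(C)C | intermediate
13 | (2S,3S,4E)-2-(but-3-en-1-yl)-3-[(tert-butyldiphenylsilyloxy)methyl]-7-(tert-butyldimethylsilyloxy)-4-methylhept-4-en-1-ol | OC[C@@H](CCC=C)[C@H](CO[Si](c1ccccc1)(c1ccccc1)C(C)(C)C)/C(C)=C/CCO[Si](C)(C)C(C)(C)C | intermediate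
14 | (5S,6S,7E)-5-[(phenylsulfanyl)methyl]-6-[(tert-butyldiphenylsilyloxy)methyl]-10-(tert-butyldimethylsilyloxy)-7-methyldeca-1,7-diene | C=CCC[C@H](CSc1ccccc1)[C@H](CO[Si](c1ccccc1)(c1ccccc1)C(C)(C)C)/C(C)=C/CCO[Si](C)(C)C(C)(C)C | intermediate
15 | methacrolein (2-methylprop-2-enal) | C=C(C)C=O | starting material
16 | (2E,6S,7S,8E)-6-[(phenylsulfanyl)methyl]-7-[(tert-butyldiphenylsilyloxy)methyl]-11-(tert-butyldimethylsilyloxy)-2,8-dimethylundeca-2,8-dienal | O=C/C(C)=C/CC[C@H](CSc1ccccc1)[C@H](CO[Si](c1ccccc1)(c1ccccc1)C(C)(C)C)/C(C)=C/CCO[Si](C)(C)C(C)(C)C | intermediate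
17 | (2E,6S,7S,8E)-11-hydroxy-6-[(phenylsulfanyl)methyl]-7-[(tert-butyldiphenylsilyloxy)methyl]-2,8-dimethylundeca-2,8-dienal | O=C/C(C)=C/CC[C@H](CSc1ccccc1)[C@H](CO[Si](c1ccccc1)(c1ccccc1)C(C)(C)C)/C(C)=C/CCO | intermediate
18 | (2E,6S,7S,8E)-6-[(phenylsulfanyl)methyl]-7-[(tert-butyldiphenylsilyloxy)methyl]-2,8-dimethylundeca-2,8-dienedial | O=C/C(C)=C/CC[C@H](CSc1ccccc1)[C@H](CO[Si](c1ccccc1)(c1ccccc1)C(C)(C)C)/C(C)=C/CC=O | intermediate
19 | (2E,6S,7S,8E,10E)-11-(tert-butyldimethylsilyloxy)-6-[(phenylsulfanyl)methyl]-7-[(tert-butyldiphenylsilyloxy)methyl]-2,8-dimethylundeca-2,8,10-trienal | O=C/C(C)=C/CC[C@H](CSc1ccccc1)[C@H](CO[Si](c1ccccc1)(c1ccccc1)C(C)(C)C)/C(C)=C/C=C/O[Si](C)(C)C(C)(C)C | intermediate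
20 | (3S,4R,5S,8S,9S,10R)-3-(tert-butyldimethylsilyloxy)-11-(tert-butyldiphenylsilyloxy)-12-(phenylsulfanyl)-4-formyl-4-nor-drim-1-ene (trans-fused cycloadduct) | C(Sc1ccccc1)[C@H]1CC[C@@H]2[C@@](C)(C=O)[C@@H](O[Si](C)(C)C(C)(C)C)C=C[C@@]2(C)[C@H]1CO[Si](c1ccccc1)(c1ccccc1)C(C)(C)C | intermediate
21 | 4-methylbenzenesulfonylhydrazone of aldehyde 20 | C(Sc1ccccc1)[C@H]1CC[C@@H]2[C@@](C)(/C=N/NS(=O)(=O)c3ccc(C)cc3)[C@@H](O[Si](C)(C)C(C)(C)C)C=C[C@@]2(C)[C@H]1CO[Si](c1ccccc1)(c1ccccc1)C(C)(C)C | intermediate
22 | (3S,5S,8S,9S,10R)-3-(tert-butyldimethylsilyloxy)-11-(tert-butyldiphenylsilyloxy)-12-(phenylsulfanyl)drim-1-ene | C(Sc1ccccc1)[C@H]1CC[C@@H]2C(C)(C)[C@@H](O[Si](C)(C)C(C)(C)C)C=C[C@@]2(C)[C@H]1CO[Si](c1ccccc1)(c1ccccc1)C(C)(C)C | intermediate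
23 | phenyl sulfoxide of 22 (mixture at sulfur) | O=S(c1ccccc1)C[C@H]1CC[C@@H]2C(C)(C)[C@@H](O[Si](C)(C)C(C)(C)C)C=C[C@@]2(C)[C@H]1CO[Si](c1ccccc1)(c1ccccc1)C(C)(C)C | intermediate
24 | (3S,5S,9S,10R)-3-(tert-butyldimethylsilyloxy)-11-(tert-butyldiphenylsilyloxy)drima-1,8(12)-diene | C=C1CC[C@@H]2C(C)(C)[C@@H](O[Si](C)(C)C(C)(C)C)C=C[C@@]2(C)[C@H]1CO[Si](c1ccccc1)(c1ccccc1)C(C)(C)C | intermediate
25 | (3S,5S,9S,10R)-drima-1,8(12)-diene-3,11-diol | C=C1CC[C@@H]2C(C)(C)[C@@H](O)C=C[C@@]2(C)[C@H]1CO | intermediate
26 | (5S,9S,10R)-11-hydroxydrima-1,8(12)-dien-3-one | C=C1CC[C@@H]2C(C)(C)C(=O)C=C[C@@]2(C)[C@H]1CO | intermediate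
27 | isofraxidin (7-hydroxy-6,8-dimethoxy-2H-chromen-2-one) | Oc1c(OC)cc2ccc(=O)oc2c1OC | starting material
28 | 7-{[(1S,4aS,8aR)-5,5,8a-trimethyl-2-methylidene-6-oxo-1,2,3,4,4a,5,6,8a-octahydronaphthalen-1-yl]methoxy}-6,8-dimethoxy-2H-chromen-2-one | C=C1CC[C@@H]2C(C)(C)C(=O)C=C[C@@]2(C)[C@H]1COc1c(OC)cc2ccc(=O)oc2c1OC | target

Total step count: 17. Longest linear sequence: 17 steps (from but-2-yn-1-ol).

**Steps most likely to fail**

Step 12. The Lewis acid may divert the silyl dienol ether into an open-chain Mukaiyama–Michael pathway that stops after the first bond, or strip the silyl group. Endo control may also erode if the reaction has to be run warm. The fallback gives up the formyl activator and the promoter; it sets out from 14 and returns at 22. Cross-metathesis of 14 with 2-methylbut-2-ene (second-generation Grubbs catalyst) should give the 2-methylprop-1-enyl-terminated sulfide F1. HF·pyridine then gives the primary alcohol F2, Dess–Martin periodinane the β,γ-unsaturated aldehyde F3, and TBSOTf/Et3N the silyl dienol ether F4. Neutral thermal cycloaddition of F4 (toluene, BHT, 190 °C, sealed tube, or 12 kbar at 60 °C) forms the same two bonds and carries the gem-dimethyl group directly, so step 13 falls away. The C8 anchor still fixes the diene face, but ring-fusion control then rests on sterics alone.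

Step 3. Enantiocontrol may be incomplete, because the vinylzinc is Z-trisubstituted, the aldehyde is unbranched and lithium halides promote a racemic background addition. The fallback sets out from 3 and 4 and returns at 7. Vinyllithium 5 is added directly to 4 to give the racemic alcohol F5. Dess–Martin oxidation gives the (Z)-enone F6, and reduction with BH3·SMe2 and (S)-2-methyl-CBS-oxazaborolidine is expected to return the (R)-carbinol 7.

Step 17. The redox condensation may stall, because the phenol is flanked by two methoxy groups and the alcohol is β-branched on an axial CH2; the activated alcohol may then decompose. The fallback sets out from 26 and returns at 28. MsCl/Et3N gives the mesylate F7, which is displaced by the caesium phenoxide of 27 (Cs2CO3, NaI cat., DMF, 70 °C) in an SN2 alkylation.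

**Further compounds**
F1 | step 12 | (5S,6S,7E)-configured analogue of 14 with a CH=C(CH3)2 terminus | CC(C)=CCC[C@H](CSc1ccccc1)[C@H](CO[Si](c1ccccc1)(c1ccccc1)C(C)(C)C)/C(C)=C/CCO[Si](C)(C)C(C)(C)C
F2 | step 12 | primary C3 alcohol from F1 | CC(C)=CCC[C@H](CSc1ccccc1)[C@H](CO[Si](c1ccccc1)(c1ccccc1)C(C)(C)C)/C(C)=C/CCO
F3 | step 12 | β,γ-unsaturated C3 aldehyde from F2 | CC(C)=CCC[C@H](CSc1ccccc1)[C@H](CO[Si](c1ccccc1)(c1ccccc1)C(C)(C)C)/C(C)=C/CC=O
F4 | step 12 | (1E,3E)-silyl dienol ether from F3 | CC(C)=CCC[C@H](CSc1ccccc1)[C@H](CO[Si](c1ccccc1)(c1ccccc1)C(C)(C)C)/C(C)=C/C=C/O[Si](C)(C)C(C)(C)C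
F5 | step 3 | racemic (4Z)-1-(tert-butyldimethylsilyloxy)-6-(tert-butyldiphenylsilyloxy)-4-methylhex-4-en-3-ol | OC(CCO[Si](C)(C)C(C)(C)C)/C(C)=C\CO[Si](c1ccccc1)(c1ccccc1)C(C)(C)C
F6 | step 3 | (4Z)-1-(tert-butyldimethylsilyloxy)-6-(tert-butyldiphenylsilyloxy)-4-methylhex-4-en-3-one | O=C(CCO[Si](C)(C)C(C)(C)C)/C(C)=C\CO[Si](c1ccccc1)(c1ccccc1)C(C)(C)C
F7 | step 17 | methanesulfonate of alcohol 26 | C=C1CC[C@@H]2C(C)(C)C(=O)C=C[C@@]2(C)[C@H]1COS(C)(=O)=O
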